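| setting | theta | epsilon | Tuesday's | Friday's | Wednesday's | Saturday's | Thursday's |
|---|---|---|---|---|---|---|---|
| substrate | 0.10 M | 0.10 M | 0.10 M | 0.10 M | 0.10 M | 0.10 M | 0.10 M |
| coupling partner | 0.035 M | 0.84 M | 0.0600 M | 0.120 M | 0.250 M | 0.500 M | 1.00 M |
| remark | run made earlier | run made earlier |  |  |  |  |  |
| time |  |  | 25 min | 25 min | 25 min | 25 min | 25 min |

- theta (time / min: target / %, substrate / %): 2.00: 7.0, 83.4; 6.00: 20.7, 59.9; 12.0: 34.7, 40.7; 20.0: 44.7, 27.2
- epsilon (time / min: target / %, substrate / %): 1.33: 2.7, 18.8; 3.00: 1.9, 5.4; 8.00: 3.1, 4.7; 20.0: 5.8, 3.6

(readings scatter by 1 percentage point)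

* amount of target at the end, in percent of the substrate charged for Tuesday's, Friday's, Wednesday's, Saturday's, Thursday's, in this order
* how that number moves from the first to the last of them (falls, then rises / falls all the way / rises, then falls / rises all the way / hardly changes)

- "hardly changes" means that all values lie within two and a half points (for a concentration: within two and a half percent of the largest)

1. In the epsilon run a leftover of 4.7% substrate stood at 8.00 min, beside 3.1% target. I assumed that the missing 92.2% was substrate held by coupling partner, one to one.

2. From this reading 26.2 L mol⁻¹ came out for the binding quotient K, defined as held substrate over c(substrate) times free c(coupling partner). K is the association constant of the binding, and its leftover carries a scatter of 1 percentage point.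

3. A rising row would need the target to take up coupling partner, or its rate constant per free substrate to grow with c(coupling partner). The theta run reached 0.0447 M target from a 0.035 M charge of partner. The readings gave 0.0432 min⁻¹ in theta and 0.0510 min⁻¹ in epsilon, a factor 1.18 against a factor 24.0 in partner.

4. Binding in epsilon had a time constant of 0.796 min. Scaled to Tuesday's charge it became 11.1 min, shorter than 25 min, so I treated binding as balanced.

5. With K, the free share of substrate was 0.627 for Tuesday's and 0.0405 for Thursday's. I assumed that the pool of free and held substrate lost material to target and by no other route, an assumption that ignored any other drain on the pool. On that assumption I reckoned time constants of 37.0 min for Tuesday's and 573 min for Thursday's. On the same assumption, the fraction left after 25 min gave 49.1% target for Tuesday's. For Thursday's it gave 6.17%, counting the 1.9% that epsilon held at 3.00 min. At fixed K the free share shrinks as partner grows, so I expected the row to fall throughout.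

6. The forecast read 46%, 32%, 20%, 11%, 6%, falls all the way, with a target that “then leaks out slowly”.

7. The flasks gave 43.8%, 31.8%, 20.1%, 11.9%, 6.64%: falls all the way.

    substrate + coupling partner ⇌ intermediate A (K = 22.0 L mol⁻¹, k = 1.70 L mol⁻¹ min⁻¹)
    intermediate A ⇌ intermediate B (K = 0.720, k = 0.00300 min⁻¹)
    substrate → target (k = 0.0450 min⁻¹)
    coupling partner + intermediate B → intermediate C (k = 5.80 L mol⁻¹ min⁻¹)
    intermediate C → intermediate D (k = 0.0920 min⁻¹)
    intermediate D → side product A (k = 0.0230 min⁻¹)
    substrate + intermediate A → side product B (k = 0.730 L mol⁻¹ min⁻¹)

8. At the end Saturday's held 56.1% intermediate A and 5.47% substrate, with 85% of its coupling partner unbound. For Saturday's, K puts substrate over intermediate A at 0.0900, and the flask stood at 0.0975. For Tuesday's, K gives 1.21, and the flask stood at 1.17.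

All runs are calculated with constants of no real substance, noise included.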